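Freeze the number that two winter readings give alike: the fraction of the remaining substrate that turns to product per minute, which reads 0.125 /min from the last reading and 0.126 /min from the one at 2.50 min, so I carry this decay constant, a pseudo-first-order constant, and multiply it by the time substrate spends in the mixture to get its exposure.

| setting | winter | spring | autumn | midnight | Wednesday's | Tuesday's | Saturday's | Thursday's |
|---|---|---|---|---|---|---|---|---|
| substrate | 20 mM | 20 mM | 20 mM | 20 mM | 20 mM | 20 mM | 20 mM (fed, over 4.80 min) | 20 mM |
| coupling partner | 40 mM | 40 mM | 40 mM | 60 mM | 40.0 mM | 40.0 mM | 40.0 mM | 40.0 mM (fed, over 4.80 min) |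
| initiator | 2 mM | 1.3 mM | 3 mM | 2 mM | 2.0 mM | 2.0 mM | 2.0 mM | 2.0 mM |
| remark | run made earlier | run made earlier | run made earlier | run made earlier | one stirred flow tank at steady state, fed with the mixture as stated, mean residence time 6.0 min | a closed flask charged with all of it at once and left for 6.0 min | a stirred flask in which substrate is dosed at a steady rate over 4.80 min without added volume, worked up at 6.0 min | all but coupling partner at the start; coupling partner goes in evenly over 4.80 min, the run ends at 6.0 min |
| time |  |  |  |  |  | 6.0 min | 6.0 min | 6.0 min |

| run | time / min | product / % | substrate / % |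
|---|---|---|---|
| winter | 0.333 | 4.9 | 98.1 |
| winter | 1.00 | 10.8 | 89.2 |
| winter | 1.50 | 15.5 | 84.1 |
| winter | 2.50 | 27.0 | 74.1 |
| winter | 4.00 | 40.4 | 60.9 |
| winter | 5.00 | 47.0 | 52.1 |
| winter | 6.00 | 52.9 | 46.0 |
| spring | 0.250 | 2.8 | 99.6 |
| spring | 0.667 | 5.8 | 92.7 |
| spring | 1.33 | 13.2 | 86.9 |
| spring | 2.00 | 19.0 | 81.9 |
| spring | 3.00 | 25.3 | 74.6 |
| spring | 4.00 | 32.9 | 67.8 |
| spring | 5.00 | 38.2 | 61.0 |
| autumn | 0.667 | 10.0 | 89.9 |
| autumn | 1.33 | 17.8 | 80.7 |
| autumn | 2.00 | 25.5 | 71.2 |
| autumn | 3.00 | 37.3 | 59.5 |
| autumn | 4.00 | 45.7 | 52.0 |
| autumn | 5.00 | 53.9 | 45.0 |
| midnight | 0.417 | 5.8 | 95.3 |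
| midnight | 0.667 | 8.8 | 94.0 |
| midnight | 1.33 | 16.3 | 83.6 |
| midnight | 2.50 | 28.8 | 71.8 |
| midnight | 5.00 | 49.6 | 51.4 |

(scatter of a reading: 1 percentage point)

- the stated concentrations are those of everything mixed, before any reaction; amounts are the same in each set-up
- the numbers in the tables scatter by 1 percentage point (one standard deviation)
- the feed brings no volume worth counting
- the earlier runs were made in a closed, stirred flask

1. the set-up with the highest amount of product at the outlet or at the end, in percent of the substrate put in ("none" if the first two lie within 2 percentage points) (Wednesday's / Tuesday's / Saturday's / Thursday's / none)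
2. amount of product at the outlet or at the end, in percent of the substrate put in, Wednesday's
3. amount of product at the outlet or at the end, in percent of the substrate put in, Tuesday's
4. amount of product at the outlet or at the end, in percent of the substrate put in, Saturday's
5. amount of product at the outlet or at the end, in percent of the substrate put in, Thursday's

1. Closed vessel: Tuesday's is the winter recipe, so its exposure is 0.753 and its product 52.9 %, which is the winter reading again and no check.

2. Tank: in Wednesday's, steady state sets the feed against decay at the outlet level, so my product share is exposure over one plus exposure, 43.0 %, which is less than my figure for Tuesday's.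

3. Substrate feed: in Saturday's, each portion is exposed from its entry onward, so I average the survival over the 4.80 min of feeding and let the mean decay for the remaining time, which gives 35.4 %.

4. Partner feed: the midnight run, with 60 mM of partner, has a constant 1.08 times the winter one at 5.00 min. I assume a saturating curve through zero, whose knee, the level where the rate stands midway to its ceiling, reads 11.3 mM, a loose reading given the scatter. Thursday's feed, reckoned without any consumption of partner, takes 1.36 min to reach it, and I crudely count that lag as lost exposure, which gives 44.2 %.

5. So I commit to Tuesday's, above the others. The forecast also names Tuesday's, with 43.2 %, 53 %, 35.7 % and 50 % in the order Wednesday's, Tuesday's, Saturday's, Thursday's, and it differs from me on Thursday's, which it puts higher, saying of that feed “it nearly matches batch”.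

6. The flask gives Tuesday's, with 43.2 %, 53.0 %, 36.1 % and 44.2 % in the same order.

    initiator → 2 initiating radical (k = 0.00519 /min)
    substrate + initiating radical → capped initiator + first chain carrier (k = 1.28 × 10⁶ /M/s)
    coupling partner + first chain carrier ⇌ product + second chain carrier (K = 21.4, k = 24300 /M/s)
    substrate + second chain carrier → by-product + first chain carrier (k = 99000 /M/s)
    first chain carrier → ended carrier (k = 116 /min)
    2 first chain carrier → ended chains A (k = 3.00 × 10⁶ /M/s)
    2 second chain carrier → ended chains B (k = 3.00 × 10⁸ /M/s)

Tuesday's is not at rest at 6.0 min, with 46.9 % of its substrate still there. For Tuesday's my constant gives an exposure of 7.50 by 60.0 min, leaving 0.0537 % of the substrate. Computed, Tuesday's then holds 0 % substrate and 99.7 % product, with 50.2 % of the partner's own charge and 73.2 % of the initiator's own charge remaining, so substrate is the limiting reagent.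

For the same flask as Tuesday's read at 1.5 min, the constant gives 17.1 %; the computed flask gives 16.9 %.

(The numbers in the tables were generated by integration with constants of no real substance.)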